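Assumption: THF numbering is used with lignan numbering in parentheses (C2 = C7, C3 = C8, C4 = C8′, C5 = C9′). Compounds 1, 2 and 4 are taken as commercial. Numbering follows the forward route.

## Retrosynthetic overview
1. The only ring, the THF, is closed last. The O–C2 bond comes from C2-symmetric (−)-secoisolariciresinol by dehydrogenative benzylic C–H etherification through a p-quinone methide, which is the biosynthetic reductase step run backwards. The reacting sites are homotopic, so one product forms, and C2 is set by substrate control.
2. (−)-Secoisolariciresinol comes from reduction and debenzylation of a (2R,3R)-2,3-dibenzylsuccinyl bis(oxazolidinone).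
3. The central C3–C4 (C8–C8′) bond comes from oxidative homodimerisation of a single Evans imide enolate. This one step sets both carbon stereocentres.
4. The monomer comes from dihydroferulic acid, benzyl bromide and (S)-4-isopropyloxazolidin-2-one.

## Route

**Step 1**
Reactants: 1, dihydroferulic acid [3-(4-hydroxy-3-methoxyphenyl)propanoic acid]; 2, benzyl bromide
Product: 3, 3-[4-(benzyloxy)-3-methoxyphenyl]propanoic acid
Conditions: BnBr (1.2 equiv), NaOH (3 equiv), EtOH/H2O, reflux; then aq HCl
Reagents that add atoms: benzyl bromide, BrCc1ccccc1
Why: Williamson ether synthesis on the phenoxide/carboxylate dianion, in which the phenoxide is the better nucleophile in protic medium and any benzyl ester formed is saponified in situ; no stereocentre is involved.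

**Step 2**
Reactants: 3; 4, (S)-4-isopropyl-1,3-oxazolidin-2-one
Product: 5, (4S)-3-{3-[4-(benzyloxy)-3-methoxyphenyl]propanoyl}-4-isopropyl-1,3-oxazolidin-2-one
Conditions: PivCl, Et3N, THF, −20 °C; then LiCl, 4, −20 °C → rt
Reagents that add atoms: (S)-4-isopropyloxazolidin-2-one, CC(C)[C@H]1COC(=O)N1
Why: Mixed-anhydride N-acylation of an Evans auxiliary, in which the oxazolidinone attacks the unhindered acyl carbonyl rather than the pivaloyl one; the auxiliary stereocentre is untouched.

**Step 3**
Reactants: 5 (two molecules)
Product: 6, (2R,3R)-2,3-bis[4-(benzyloxy)-3-methoxybenzyl]-1,4-bis[(4S)-4-isopropyl-2-oxo-1,3-oxazolidin-3-yl]butane-1,4-dione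
Conditions: LDA (1.05 equiv), THF, −78 °C, 45 min; then anhydrous CuCl2 (1.1 equiv) in DMF, −78 → 0 °C; chromatography or recrystallisation to remove the minor (R,S) and (S,S) dimers
Reagents that add atoms: none
Why: Cu(II)-mediated oxidative enolate homocoupling, in which each chelated Z-enolate/α-imidyl radical bonds on the face anti to the isopropyl group, so both new centres are R (future C3 and C4); removing the diastereomeric dimers upgrades stereopurity (Horeau-type amplification), and the dialkoxyarenes and benzyl ethers are not oxidised by Cu(II) at low temperature.

**Step 4**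
Reactants: 6
Product: 7, (2R,3R)-2,3-bis[4-(benzyloxy)-3-methoxybenzyl]butane-1,4-diol (O,O′-dibenzyl-secoisolariciresinol)
Conditions: LiBH4 (6 equiv), MeOH (6 equiv), THF, 0 °C → rt; auxiliary 4 recovered
Reagents that add atoms: none
Why: Reductive cleavage of N-acyloxazolidinones by hydride attack at the exocyclic imide carbonyl, with excess LiBH4 reducing any transient trans-lactone onward to the diol; the medium is too weakly basic to epimerise the α-centres, and the aryl benzyl ethers are inert.

**Step 5**
Reactants: 7
Product: 8, (−)-secoisolariciresinol, (2R,3R)-2,3-bis(4-hydroxy-3-methoxybenzyl)butane-1,4-diol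
Conditions: H2 (1 atm), 10% Pd/C, EtOAc/EtOH, rt
Reagents that add atoms: none
Why: Hydrogenolysis of the aryl benzyl ethers, done before ring closure because 7 has no other benzylic C–O bond whereas the C2–O bond of the final THF would be hydrogenolysable; the stereocentres are not involved.

**Step 6**
Reactants: 8
Product: 9, (+)-lariciresinol, 4-[(2S,3R,4R)-4-(4-hydroxy-3-methoxybenzyl)-3-(hydroxymethyl)tetrahydrofuran-2-yl]-2-methoxyphenol
Conditions: DDQ (0.8 equiv, slow addition), solid NaHCO3, 1,4-dioxane (0.01 M), 15 °C → rt, dark; stop at about 50–60% conversion; recovered 8 recycled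
Reagents that add atoms: none (net loss of H2)
Why: Proposed new method: DDQ removes hydride plus proton from a benzylic CH2 para to a free phenol to give a p-quinone methide at C7, and the C9′ primary OH adds in a 5-exo oxa-1,6-conjugate addition that rearomatises the ring; because 8 is C2-symmetric, both benzylic CH2 groups and both CH2OH groups are homotopic, so either oxidation gives the same compound; C2 is set under A(1,3) control (C8–H eclipses the quinone methide plane and oxygen attacks from the C8′ side), which places the aryl trans to CH2OH = (2S), also the thermodynamic isomer; sub-stoichiometric oxidant, high dilution and bicarbonate buffering limit a second oxidation (to pinoresinol) and acid-driven Friedel–Crafts closure (to cyclolariciresinol), and the α-alkoxy-substituted phenol of 9 should be slightly harder to oxidise than the 4-alkylphenols of 8; the closest known reaction types are DDQ dehydrogenation of 4-alkylphenols to p-quinone methides with alcohol capture, and acid-induced cyclisation of 7-hydroxy-dibenzylbutanediols through the same intermediate.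

## Compound list
1 | dihydroferulic acid | COc1cc(CCC(=O)O)ccc1O | starting material
2 | benzyl bromide | BrCc1ccccc1 | starting material
3 | 3-[4-(benzyloxy)-3-methoxyphenyl]propanoic acid | COc1cc(CCC(=O)O)ccc1OCc1ccccc1 | intermediate
4 | (S)-4-isopropyl-1,3-oxazolidin-2-one | CC(C)[C@H]1COC(=O)N1 | starting material
5 | (4S)-3-{3-[4-(benzyloxy)-3-methoxyphenyl]propanoyl}-4-isopropyloxazolidin-2-one | COc1cc(CCC(=O)N2[C@@H](C(C)C)COC2=O)ccc1OCc1ccccc1 | intermediate
6 | (2R,3R)-2,3-bis[4-(benzyloxy)-3-methoxybenzyl]succinyl bis[(4S)-4-isopropyloxazolidin-2-one] | COc1cc(C[C@@H](C(=O)N2[C@@H](C(C)C)COC2=O)[C@H](C(=O)N2[C@@H](C(C)C)COC2=O)Cc2ccc(OCc3ccccc3)c(OC)c2)ccc1OCc1ccccc1 | intermediate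
7 | (2R,3R)-2,3-bis[4-(benzyloxy)-3-methoxybenzyl]butane-1,4-diol | COc1cc(C[C@@H](CO)[C@H](CO)Cc2ccc(OCc3ccccc3)c(OC)c2)ccc1OCc1ccccc1 | intermediate
8 | (−)-secoisolariciresinol (2R,3R) | COc1cc(C[C@@H](CO)[C@H](CO)Cc2ccc(O)c(OC)c2)ccc1O | intermediate
9 | (+)-lariciresinol (2S,3R,4R) | COc1cc(C[C@H]2CO[C@H](c3ccc(O)c(OC)c3)[C@H]2CO)ccc1O | target

## Summary
Total step count: 6. Longest linear sequence: 6 (fully linear; step 3 joins two copies of 5).

Steps most likely to fail:
1. **Step 6, selective single quinone methide oxidation and cyclisation.** The risks are over-oxidation, arene capture, elimination to the styrene, and DDQ adducts. Fallback: stop aiming for mono-selectivity. Oxidise both homotopic benzylic positions (≥2.2 equiv oxidant) to C2-symmetric (+)-pinoresinol, in which both quinone methides are captured to give the cis-fused furofuran. Then reopen one of its two equivalent benzylic C–O bonds by controlled hydrogenolysis (H2, Pd/C) to give 9. Any pinoresinol formed in the original step can be sent down the same path.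
2. **Step 3, oxidative homocoupling.** The risks are moderate yield and dr, and α-chlorination. Fallback: build the C8–C8′ connectivity by polar, stepwise chemistry instead.
   - Evans alkylation of 5 with tert-butyl bromoacetate.
   - LiBH4 reduction and acid lactonisation to the (R)-β-benzyl-γ-butyrolactone.
   - Trans-selective α-alkylation with 4-(benzyloxy)-3-methoxybenzyl bromide.
   - LiAlH4 reduction to the same diol 7.
3. **Step 4, double reductive removal of the auxiliary from a hindered bis-imide.** The risks are endocyclic ring opening and stalling at the lactone or hydroxy-imide. Fallback: separate cleavage from reduction. Hydrolyse with LiOH/H2O2 to the (2R,3R)-dibenzylsuccinic acid, recovering the auxiliary, then reduce the diacid with BH3·THF to 7.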